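The benzo ring is disconnected at C3a–C4 and C7–C7a. The contiguous carbons C4(Br), C5(Br), C6(Br) and C7(H) of ring B (the carbocycle) are taken intact from the diene of 2,3,4-tribromothiophene 1,1-dioxide. Ring A (the pyrrole), already carrying both methylsulfanyl groups, supplies C3a and C7a through the pyrrole C4=C5 bond. One operation, an inverse-demand [4+2] addition followed by SO2 extrusion, closes the carbocycle and fixes the Br3/H pattern. The precursor is N-Boc-2,3-bis(methylsulfanyl)pyrrole: Boc directs the C2 sulfenylation, keeps nitrogen out of side reactions and is cleaved last, after DDQ aromatisation.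

Key step: step 5

Remark: 12 and 13 are racemic (one enantiomer drawn) and their stereocentres vanish on aromatisation; 2,3,4-tribromothiophene is taken as a catalogue compound.

Step 1
Reactants: 1 3-bromo-1-(triisopropylsilyl)pyrrole; 2 dimethyl disulfide
Product: 4 3-(methylsulfanyl)-1-(triisopropylsilyl)pyrrole, via 3-lithio-1-(triisopropylsilyl)pyrrole 3 (not isolated)
Conditions: n-BuLi, THF, −78 °C; then MeSSMe, −78 °C to rt
Reagents that add atoms: dimethyl disulfide 2, CSSC
Why: Bromine–lithium exchange is fast at −78 °C, the bulky silyl group shields both α-positions so that the 3-lithio species 3 should not isomerise, and S–S cleavage of the disulfide by the aryllithium (sulfenylation) should give 4.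

Step 2
Reactants: 4 3-(methylsulfanyl)-1-(triisopropylsilyl)pyrrole
Product: 6 tert-butyl 3-(methylsulfanyl)pyrrole-1-carboxylate, via 3-(methylsulfanyl)-1H-pyrrole 5 (not isolated)
Conditions: Bu4NF, THF, 0 °C; then Boc2O, DMAP (cat.), rt
Reagents that add atoms: di-tert-butyl dicarbonate, CC(C)(C)OC(=O)OC(=O)OC(C)(C)C
Why: Fluoride-induced N–Si cleavage frees the pyrrole nitrogen, which should be acylated in the same flask by Boc2O under DMAP catalysis (carbamate formation), so that the electron-rich NH-pyrrole 5 need not be handled.

Step 3
Reactants: 6 tert-butyl 3-(methylsulfanyl)pyrrole-1-carboxylate; 2 dimethyl disulfide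
Product: 8 tert-butyl 2,3-bis(methylsulfanyl)pyrrole-1-carboxylate, via tert-butyl 2-lithio-3-(methylsulfanyl)pyrrole-1-carboxylate 7 (not isolated)
Conditions: LiN(iPr)2, THF, −78 °C; then MeSSMe, −78 °C
Reagents that add atoms: dimethyl disulfide 2, CSSC
Why: In this directed ortho-metalation the carbamate carbonyl guides the amide base to an α-position and the adjacent sulfur acidifies C2–H, so the doubly flanked C2 should be lithiated kinetically and 7 sulfenylated at −78 °C before equilibration or carbamate migration can set in.

Step 4
Reactants: 9 2,3,4-tribromothiophene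
Product: 11 2,3,4-tribromothiophene 1,1-dioxide, via 2,3,4-tribromothiophene 1-oxide 10 (not isolated)
Conditions: CF3CO3H [from (CF3CO)2O and 50% aq. H2O2], CH2Cl2, 0 °C to rt
Reagents that add atoms: trifluoroperacetic acid, OOC(=O)C(F)(F)F
Why: Electrophilic S-oxidation of an electron-poor thiophene needs the strongest peracid, which should carry the sulfur through the S-oxide 10 (oxidised faster than the thiophene) to the non-aromatic sulfone 11, whose three bromines should slow the self-dimerisation typical of thiophene dioxides (11 is used without delay).

Step 5
Reactants: 8 tert-butyl 2,3-bis(methylsulfanyl)pyrrole-1-carboxylate; 11 2,3,4-tribromothiophene 1,1-dioxide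
Product: 13 tert-butyl cis-4,5,6-tribromo-2,3-bis(methylsulfanyl)-3a,7a-dihydroindole-1-carboxylate (racemic), via bridged 7-thianorbornene dioxide adduct 12 (not isolated)
Conditions: PhMe, 100 °C, N2 sweep; 11 added slowly to 8 (1.5 equiv)
Reagents that add atoms: none
Why: Proposed new method: sulfone 11 is a cisoid-locked, strongly electron-poor diene (sulfonyl group and three bromines) that should add across the C4=C5 π bond of 8 in an asynchronous inverse-demand [4+2] cycloaddition, the pyrrole α-carbon C5 bonding ahead to the CH terminus of the diene, after which the strained bridged sulfone 12 should extrude SO2 cheletropically at the reaction temperature to leave 13. The closest known reaction type is the cycloaddition/SO2 extrusion of tetrahalothiophene 1,1-dioxides with enol ethers, enamines and simple alkenes; its extension to a pyrrole double bond is reasonable because the N-acyl group lowers the aromatic stabilisation that has to be given up and because irreversible SO2 loss drains reversible competing adducts (for example those in which the pyrrole reacts as the 4π partner). Ring B closes in a six-membered [4π+2π] mode that forms C7–C7a and C3a–C4, or, should the addition be stepwise, by collapse of the sulfonyl- and bromine-stabilised carbanion onto the cationic pyrrole carbon C4 of the zwitterion. The new stereocentres C3a and C7a are set cis by suprafacial delivery of both bonds to one face of the ring double bond (control by substrate geometry, racemic), and both are erased in step 6. Three selectivities are needed: site (C4=C5 and not the fully substituted C2=C3, which two SMe groups block), periselectivity (sulfone as diene), and orientation, which is secured by pairing the most nucleophilic carbon of 8 (C5, α to nitrogen and terminus of the S–C2=C3–C4=C5 push system) with the unhindered CH terminus of 11, where attack leaves the negative charge on the carbon bearing both bromine and the sulfonyl group, so that hydrogen should end at C7 and bromine at C4, C5 and C6.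

Step 6
Reactants: 13 tert-butyl cis-4,5,6-tribromo-2,3-bis(methylsulfanyl)-3a,7a-dihydroindole-1-carboxylate
Product: 14 tert-butyl 4,5,6-tribromo-2,3-bis(methylsulfanyl)indole-1-carboxylate
Conditions: DDQ, PhH, rt
Reagents that add atoms: none
Why: In this quinone dehydrogenation DDQ should abstract the hydridic, allylic C7a–H next to the carbamate nitrogen and the resulting stabilised cation should lose the C3a proton to form the aromatic indole, while thioethers and aryl bromides tolerate DDQ at room temperature and the neutral medium avoids base-induced C7a–N scission.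

Step 7
Reactants: 14 tert-butyl 4,5,6-tribromo-2,3-bis(methylsulfanyl)indole-1-carboxylate
Product: 15 4,5,6-tribromo-2,3-bis(methylsulfanyl)-1H-indole
Conditions: NaOMe (cat.), MeOH–THF, rt; then aq. NH4Cl
Reagents that add atoms: none
Why: Catalytic methoxide should transesterify the carbamate of the electron-poor indole (the indolide is a good leaving group), a mild basic N-Boc cleavage that avoids acid-promoted migration of indole sulfanyl groups and leaves the aryl bromides untouched.

Compound list
1 | 3-bromo-1-(triisopropylsilyl)pyrrole | CC(C)[Si](C(C)C)(C(C)C)n1ccc(Br)c1 | starting material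
2 | dimethyl disulfide | CSSC | starting material
3 | 3-lithio-1-(triisopropylsilyl)pyrrole | [Li]c1ccn([Si](C(C)C)(C(C)C)C(C)C)c1 | intermediate (not isolated)
4 | 3-(methylsulfanyl)-1-(triisopropylsilyl)pyrrole | CSc1ccn([Si](C(C)C)(C(C)C)C(C)C)c1 | intermediate
5 | 3-(methylsulfanyl)-1H-pyrrole | CSc1cc[nH]c1 | intermediate (not isolated)
6 | tert-butyl 3-(methylsulfanyl)pyrrole-1-carboxylate | CSc1ccn(C(=O)OC(C)(C)C)c1 | intermediate
7 | tert-butyl 2-lithio-3-(methylsulfanyl)pyrrole-1-carboxylate | [Li]c1c(SC)ccn1C(=O)OC(C)(C)C | intermediate (not isolated)
8 | tert-butyl 2,3-bis(methylsulfanyl)pyrrole-1-carboxylate | CSc1ccn(C(=O)OC(C)(C)C)c1SC | intermediate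
9 | 2,3,4-tribromothiophene | Brc1csc(Br)c1Br | starting material
10 | 2,3,4-tribromothiophene 1-oxide (racemic at sulfur) | O=S1C=C(Br)C(Br)=C1Br | intermediate (not isolated)
11 | 2,3,4-tribromothiophene 1,1-dioxide | O=S1(=O)C=C(Br)C(Br)=C1Br | intermediate
12 | tert-butyl 7,8,9-tribromo-4,5-bis(methylsulfanyl)-10-thia-3-azatricyclo[5.2.1.0^2,6]deca-4,8-diene-3-carboxylate 10,10-dioxide (endo adduct, pyrroline ring anti to the SO2 bridge, ring-fusion hydrogens cis; racemic, one enantiomer drawn) | CSC1=C(SC)[C@@H]2[C@H](N1C(=O)OC(C)(C)C)[C@@H]3C(Br)=C(Br)[C@@]2(Br)S3(=O)=O | intermediate (not isolated)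
13 | tert-butyl cis-4,5,6-tribromo-2,3-bis(methylsulfanyl)-3a,7a-dihydroindole-1-carboxylate (racemic, one enantiomer drawn) | CSC1=C(SC)[C@H]2C(Br)=C(Br)C(Br)=C[C@H]2N1C(=O)OC(C)(C)C | intermediate
14 | tert-butyl 4,5,6-tribromo-2,3-bis(methylsulfanyl)indole-1-carboxylate | CSc1c(SC)c2c(Br)c(Br)c(Br)cc2n1C(=O)OC(C)(C)C | intermediate
15 | 4,5,6-tribromo-2,3-bis(methylsulfanyl)-1H-indole | CSc1[nH]c2cc(Br)c(Br)c(Br)c2c1SC | target

Total step count: 7.
Longest linear sequence: 6 steps (steps 1, 2, 3, 5, 6, 7); step 4 is a one-step side branch.

Steps most likely to fail

Step 5. The aromatic C4=C5 bond may not engage before the sulfone dimerises. The orientation may also invert, with pyrrole C4 bonding to the CH terminus and so leading into the 5,6,7-tribromo series. The first-formed zwitterion may rearomatise by proton loss instead of closing the ring, or the pyrrole may react as the 4π partner. The fallback uses known chemistry and gives up the ring-from-ring construction for a Gassman indole synthesis. It sets out from dimethyl disulfide 2 together with purchased, symmetrical 3,4,5-tribromoaniline F1, whose two equivalent ortho positions make the 4,5,6-pattern unambiguous. N-Chlorination with tert-butyl hypochlorite (CH2Cl2, −78 °C) should give N-chloro-3,4,5-tribromoaniline F2. Addition of (methylsulfanyl)acetaldehyde dimethyl acetal should give the azasulfonium salt (2,2-dimethoxyethyl)(methyl)[(3,4,5-tribromophenyl)amino]sulfonium chloride F3. Et3N should then form the ylide, which undergoes Sommelet–Hauser [2,3]-shift to 3,4,5-tribromo-2-[2,2-dimethoxy-1-(methylsulfanyl)ethyl]aniline F4. Acid-catalysed ring closure with loss of methanol should give 4,5,6-tribromo-3-(methylsulfanyl)-1H-indole F5. Disulfide 2 is cleaved with SO2Cl2 to methanesulfenyl chloride F6, which should sulfenylate F5 at C3 to give 4,5,6-tribromo-3,3-bis(methylsulfanyl)-3H-indole F7. A 1,2-sulfanyl shift to C2 and proton loss bring the sequence back to the route at the target 15.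

Step 6. Aromatisation may take the wrong path, C7a–N scission with the carbamate nitrogen as leaving group, which opens the five-membered ring. The oxidant may also attack sulfur or the electron-rich ketene N,S-acetal. The fallback reverses the order of the end game and sets out from 13. The carbamate is cleaved first under non-protic conditions (Me3SiOTf, 2,6-lutidine, CH2Cl2, 0 °C; then MeOH) to give cis-4,5,6-tribromo-2,3-bis(methylsulfanyl)-3a,7a-dihydro-1H-indole F8. In F8 nitrogen is no longer a leaving group. As an electron-rich cyclic amine F8 should be dehydrogenated by activated MnO2 (CH2Cl2, rt) in the manner of an indoline-to-indole oxidation. The fallback rejoins the route at the target 15, bypassing 14.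

Step 3. Deprotonation or trapping may occur at C5 instead of C2 through equilibration of the α-lithio species, or the carbamate may migrate from nitrogen to carbon in 7. The fallback replaces directed metalation by electrophilic aromatic substitution and sets out from 4. Desilylation with Bu4NF and isolation gives 5, which is treated with one equivalent of methanesulfenyl chloride F6 (from 2 and SO2Cl2; CH2Cl2, −78 °C). Attack should occur at C2, the α-carbon ortho to the donor sulfur, to give 2,3-bis(methylsulfanyl)-1H-pyrrole F9. Boc2O with catalytic DMAP then returns to the route at 8.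

Further compounds
F1 | step 5 | 3,4,5-tribromoaniline | Nc1cc(Br)c(Br)c(Br)c1
F2 | step 5 | N-chloro-3,4,5-tribromoaniline | ClNc1cc(Br)c(Br)c(Br)c1
F3 | step 5 | (2,2-dimethoxyethyl)(methyl)[(3,4,5-tribromophenyl)amino]sulfonium chloride | COC(C[S+](C)Nc1cc(Br)c(Br)c(Br)c1)OC.[Cl-]
F4 | step 5 | 3,4,5-tribromo-2-[2,2-dimethoxy-1-(methylsulfanyl)ethyl]aniline (racemic) | COC(OC)C(SC)c1c(N)cc(Br)c(Br)c1Br
F5 | step 5 | 4,5,6-tribromo-3-(methylsulfanyl)-1H-indole | CSc1c[nH]c2cc(Br)c(Br)c(Br)c12
F6 | step 5 | methanesulfenyl chloride | CSCl
F7 | step 5 | 4,5,6-tribromo-3,3-bis(methylsulfanyl)-3H-indole | CSC1(SC)C=Nc2cc(Br)c(Br)c(Br)c21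
F8 | step 6 | cis-4,5,6-tribromo-2,3-bis(methylsulfanyl)-3a,7a-dihydro-1H-indole (racemic, one enantiomer drawn) | CSC1=C(SC)[C@H]2C(Br)=C(Br)C(Br)=C[C@H]2N1
F9 | step 3 | 2,3-bis(methylsulfanyl)-1H-pyrrole | CSc1cc[nH]c1SC
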